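Ring B (C2, C3, C7, C8, C9) is not cyclised but made by contracting a cyclohexanone. The feature used is that C7 of ring B carries both the ring ketone C8 and the oxygenated two-carbon branch C10, an arrangement that arises when the acyl carbon of a 2-methyl-2,3-epoxycyclohexanone migrates. One Lewis-acid step forms C7–C8, closes ring B and turns C10 into an acetyl carbonyl. The trans C2–C3 fusion comes unchanged from an equilibrated cryptone–isoprene decalone. The precursor is a trans-decalin with a C7–C10 epoxide and a C8 ketone that already bears the C1 methylene (C11), the C9 2-methylbutanoate and the C6 enoate, so a single reduction finishes the synthesis.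

Key step: step 11

Remarks
- Numbering (target numbering, kept for all intermediates): ring A = C1 (exocyclic methylene C11), C2, C3, C4 (isopropyl), C5, C6; ring B = C2, C3, C7, C8 (ketone), C9; C10 = carbinol carbon on C7. In the decalin intermediates C10 is a ring carbon between C7 and C8 and bears the methyl group. β = face of the C3 hydrogen, α = face of the C2 hydrogen.
- Design remark: a C1 ketone beside a C9 oxygen would be a β-oxy ketone with C2–H and C9–O antiperiplanar, and so prone to elimination. C1 is therefore methylenated before C9 is oxygenated, and both esters are attached after the last basic step.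
- Assumption: (R)-2-methylbutanoic acid and (E)-3-methylpent-2-enoic acid are bought as single isomers.

Step 1
Reactants: 1 3-methylbutanal; 2 but-3-en-2-one
Product: 4 (R)-4-isopropylcyclohex-2-en-1-one ((R)-cryptone), via keto aldehyde 3 (not isolated)
Conditions: (R)-2-[methoxy(diphenyl)methyl]pyrrolidine (5 mol %), ethyl 3,4-dihydroxybenzoate (20 mol %), neat, 4 °C; then LiOH (0.1 equiv), i-PrOH, rt
Reagents that add atoms: none
Why: Enamine-catalysed Michael addition followed by intramolecular aldol condensation (a Robinson-type annulation), in which the E-enamine of 1 should be attacked by 2 on the face away from the diphenyl(methoxy)methyl group of the (R)-catalyst, setting the isopropyl-bearing carbon (later C4) as R, and the mild hydroxide closes and dehydrates without touching that centre.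

Step 2
Reactants: 4 (R)-cryptone; 5 isoprene
Product: 7 trans-fused octalone (4R,4aR,8aS)-4-isopropyl-6-methyl-3,4,4a,5,8,8a-hexahydronaphthalen-1(2H)-one, via cis-fused adduct 6 (not isolated)
Conditions: AlCl3 (0.25 equiv), toluene, rt; aqueous work-up; then NaOCH3 (0.2 equiv), MeOH, rt
Reagents that add atoms: none
Why: Lewis-acid-catalysed Diels–Alder reaction in which the diene terminus next to the methyl-bearing carbon bonds to the enone β-carbon C3 ("para" orientation, methyl on C10) on the face opposite the C4 isopropyl group, fixing C3 with C2 cis, after which methoxide epimerises C2 through the C1 enolate to the more stable trans-decalone with the isopropyl group equatorial.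

Step 3
Reactants: 7 trans-fused octalone
Product: 8 trans-fused diene (4R,4aR,8aS)-4-isopropyl-6-methyl-1-methylene-1,2,3,4,4a,5,8,8a-octahydronaphthalene
Conditions: Ph3PCH3Br, KOC(CH3)3, THF, 0 °C → reflux
Reagents that add atoms: methyltriphenylphosphonium bromide, C[P+](c1ccccc1)(c1ccccc1)c1ccccc1.[Br-]
Why: Wittig methylenation of the only carbonyl group; C2 already has the thermodynamic trans configuration and can no longer epimerise once C1 is an alkene carbon.

Step 4
Reactants: 8 trans-fused diene
Product: 10 conjugated oxime (C8=N–OH, C10(CH3)=C7, C1 methylene retained), via nitroso chloride 9 (not isolated)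
Conditions: t-BuONO, Me3SiCl, CH2Cl2, −20 °C; then pyridine, i-PrOH, 80 °C
Reagents that add atoms: tert-butyl nitrite, CC(C)(C)ON=O (N–O of the oxime); chlorotrimethylsilane, C[Si](C)(C)Cl (chlorine, present only in 9)
Why: Electrophilic nitrosochlorination of the more electron-rich trisubstituted C8=C10 bond (nitroso group to C8, chloride to the tertiary C10) in preference to the 1,1-disubstituted C1=C11 bond, then tautomerisation and base-induced loss of HCl towards C7, the sequence that turns 1-methylcyclohexenes bearing a remote 1,1-disubstituted alkene into 2-methylcyclohex-2-enone oximes; no stereocentre of the target is formed.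

Step 5
Reactants: 10 conjugated oxime
Product: 11 2-methyl enone (trans-decalin, C8 ketone, C10(CH3)=C7, C1=C11)
Conditions: TiCl3 (aq.), ammonium acetate, THF/H2O, rt
Reagents that add atoms: water, O
Why: Reductive deoximation in which trivalent titanium cleaves the N–O bond and the conjugated imine hydrolyses in the acetate buffer, mild enough to leave the exocyclic alkene in place.

Step 6
Reactants: 11 2-methyl enone
Product: 12 α-epoxy ketone (C7–C10 epoxide on the α face, C8 ketone)
Conditions: H2O2 (30 % aq.), NaOH (aq., cat.), MeOH, 0 °C
Reagents that add atoms: hydrogen peroxide, OO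
Why: Weitz–Scheffer nucleophilic epoxidation, to which the isolated C1=C11 alkene is inert; hydroperoxide should add axially to C7 on the α face (trans to the C3 hydrogen) and the enolate closes on the same face, and this configuration is in any case erased in step 11.

Step 7
Reactants: 12 α-epoxy ketone
Product: 14 C9 β-hydroxy epoxy ketone (axial C9–OH), via potassium enolate 13 (not isolated)
Conditions: KN(SiMe3)2, THF, −78 °C; then 2-(phenylsulfonyl)-3-phenyloxaziridine, −78 °C; AcOH
Reagents that add atoms: 2-(phenylsulfonyl)-3-phenyloxaziridine, O=S(=O)(c1ccccc1)N1OC1c1ccccc1 (oxygen); potassium bis(trimethylsilyl)amide, C[Si](C)(C)[N-][Si](C)(C)C.[K+] (potassium, present only in 13)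
Why: Enolate oxidation with an N-sulfonyloxaziridine at C9, the only enolisable position because C10 is quaternary, with oxygen transfer expected axially on the β face, anti to the axial C2 hydrogen and to the epoxide oxygen, giving the axial alcohol that also avoids the peri interaction with the C1 methylene.

Step 8
Reactants: 14 C9 β-hydroxy epoxy ketone; 15 (R)-2-methylbutanoic acid
Product: 16 C9 (R)-2-methylbutanoate of 14
Conditions: DCC, DMAP (cat.), CH2Cl2, 0 °C → rt
Reagents that add atoms: none
Why: Steglich esterification under conditions that should not epimerise the α-branched acid; material from the minor enantiomer of 4 becomes a diastereomer here and can be removed by chromatography.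

Step 9
Reactants: 16 C9 ester
Product: 17 C6 α-hydroxy derivative of 16 (axial allylic alcohol)
Conditions: SeO2 (0.5 equiv), t-BuOOH, CH2Cl2, rt
Reagents that add atoms: tert-butyl hydroperoxide, CC(C)(C)OO; selenium dioxide, O=[Se]=O (oxygen carrier)
Why: Selenium dioxide allylic oxidation (ene reaction then [2,3]-sigmatropic shift), which on a 1,1-disubstituted alkene attacks the ring CH2 (C6) in preference to the methine C2 and in methylenedecalins delivers oxygen axially, here to the α face of C6, while the epoxy ketone and the ester are inert.

Step 10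
Reactants: 17 C6 α-alcohol; 18 (E)-3-methylpent-2-enoic acid
Product: 19 key-step precursor (trans-decalin, C7–C10 α-epoxide, C8 ketone, C1=C11, C9 β-O-(R)-2-methylbutanoyl, C6 α-O-(E)-3-methylpent-2-enoyl)
Conditions: DCC, DMAP (cat.), CH2Cl2, 0 °C → rt
Reagents that add atoms: none
Why: Steglich esterification of the axial allylic alcohol, whose neutral carbodiimide conditions avoid the acid chloride and amine base that could isomerise or deconjugate the E enoate.

Step 11
Reactants: 19 key-step precursor
Product: 20 ring-contracted trans-hydrindane (ring B 2-acetylcyclopentanone: C7 bears acetyl C10 and ring ketone C8; C7 unspecified, keto/enol mixture; other groups as in 19)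
Conditions: BF3·OEt2 (2 equiv), 2,6-di-tert-butyl-4-methylpyridine (0.2 equiv), CH2Cl2, −40 → 0 °C
Reagents that add atoms: none
Why: BF3 coordinates the epoxide oxygen and the C7–O bond, the one remote from the carbonyl, breaks because positive charge at C10 would sit next to the ketone; as it breaks, the acyl carbon C8 moves from C10 to C7 on the face opposite the departing oxygen while the oxygen left on C10 closes to the acetyl carbonyl. The closest known reaction is the BF3-promoted rearrangement of α,β-epoxy ketones to β-dicarbonyl compounds, which contracts 2-alkyl-2,3-epoxycyclohexanones to 2-acylcyclopentanones. Ring B is closed by this 1,2-acyl shift, a six-to-five ring contraction, and not by a cyclisation. No stereocentre is fixed: C7 lies between two carbonyl groups and is set only in step 12, while C2, C3, C4, C6 and C9 lie outside the reacting bonds and should keep their configuration. The step needs acyl migration instead of a methyl or C3-hydride shift and no ionisation of the allylic C6 ester: only the acyl shift is driven by carbonyl formation at C10 and the acyl group is the best migrating group in this rearrangement, and low temperature with a hindered pyridine as proton trap protects the allylic ester and the exocyclic alkene.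

Step 12
Reactants: 20 ring-contracted diketone
Product: 21 target CNP0224363.1 (C7 R with β-[(S)-1-hydroxyethyl] branch, C8 ketone, C9 β-(R)-2-methylbutanoate, C6 α-(E)-3-methylpent-2-enoate, C1 methylene, C4 β-isopropyl, trans C2–C3 fusion)
Conditions: Zn(BH4)2 (0.5 equiv), Et2O, −78 → −30 °C; then aq. NH4Cl
Reagents that add atoms: none
Why: Chelation-controlled reduction of a 2-substituted 1,3-diketone in which zinc bridges the C8 and C10 carbonyl oxygens, the epimer of the labile C7 with the branch β (trans to the C3–C4 bond) forms the less crowded chelate, and hydride adds to the methyl ketone from the chelate face opposite C3 to give the syn C7/C10 ketol (7R, 10S); the ring ketone is shielded on the β face by the C7 and C9 substituents, α attack would create an all-cis cyclopentane, and esters are not reduced at this temperature.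

Compound list
1 | 3-methylbutanal | CC(C)CC=O | starting material
2 | but-3-en-2-one | CC(=O)C=C | starting material
3 | (R)-2-isopropyl-5-oxohexanal | O=C[C@@H](C(C)C)CCC(C)=O | intermediate (not isolated)
4 | (R)-4-isopropylcyclohex-2-en-1-one ((R)-cryptone) | O=C1C=C[C@@H](C(C)C)CC1 | intermediate
5 | isoprene (2-methylbuta-1,3-diene) | C=CC(C)=C | starting material
6 | cis-fused adduct (4R,4aR,8aR)-4-isopropyl-6-methyl-3,4,4a,5,8,8a-hexahydronaphthalen-1(2H)-one | O=C1[C@H]2[C@H](CC(C)=CC2)[C@@H](C(C)C)CC1 | intermediate (not isolated)
7 | trans-fused octalone (4R,4aR,8aS)-4-isopropyl-6-methyl-3,4,4a,5,8,8a-hexahydronaphthalen-1(2H)-one | O=C1[C@@H]2[C@H](CC(C)=CC2)[C@@H](C(C)C)CC1 | intermediate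
8 | trans-fused diene (4R,4aR,8aS)-4-isopropyl-6-methyl-1-methylene-1,2,3,4,4a,5,8,8a-octahydronaphthalene | C=C1[C@@H]2[C@H](CC(C)=CC2)[C@@H](C(C)C)CC1 | intermediate
9 | nitroso chloride of 8 (C8 nitroso, C10 chloro; drawn as monomer, C8/C10 configuration not defined) | C=C1[C@@H]2[C@H](CC(C)(Cl)C(N=O)C2)[C@@H](C(C)C)CC1 | intermediate (not isolated)
10 | conjugated oxime (C8=N–OH, C10(CH3)=C7, C1=C11; oxime geometry not defined) | C=C1[C@@H]2[C@H](C=C(C)C(=NO)C2)[C@@H](C(C)C)CC1 | intermediate
11 | 2-methyl enone (trans-decalin, C8 ketone, C10(CH3)=C7, C1=C11, C4 β-isopropyl) | C=C1[C@@H]2[C@H](C=C(C)C(=O)C2)[C@@H](C(C)C)CC1 | intermediate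
12 | α-epoxy ketone (C7–C10 α-epoxide, C8 ketone) | C=C1[C@@H]2[C@H]([C@H]3O[C@@]3(C)C(=O)C2)[C@@H](C(C)C)CC1 | intermediate
13 | potassium C8=C9 enolate of 12 | C=C1[C@@H]2[C@H]([C@H]3O[C@@]3(C)C([O-])=C2)[C@@H](C(C)C)CC1.[K+] | intermediate (not isolated)
14 | C9 β-hydroxy (axial) epoxy ketone | C=C1[C@@H]2[C@H]([C@H]3O[C@@]3(C)C(=O)[C@@H]2O)[C@@H](C(C)C)CC1 | intermediate
15 | (R)-2-methylbutanoic acid | CC[C@@H](C)C(=O)O | starting material
16 | C9 β-O-(R)-2-methylbutanoyl epoxy ketone | C=C1[C@@H]2[C@H]([C@H]3O[C@@]3(C)C(=O)[C@@H]2OC(=O)[C@H](C)CC)[C@@H](C(C)C)CC1 | intermediate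
17 | C6 α-hydroxy (axial) derivative of 16 | C=C1[C@@H]2[C@H]([C@H]3O[C@@]3(C)C(=O)[C@@H]2OC(=O)[C@H](C)CC)[C@@H](C(C)C)C[C@@H]1O | intermediate
18 | (E)-3-methylpent-2-enoic acid | CC/C(C)=C/C(=O)O | starting material
19 | key-step precursor: trans-decalin 2-methyl-2,3-epoxy ketone with C1 methylene, C9 β-(R)-2-methylbutanoate, C6 α-(E)-3-methylpent-2-enoate | C=C1[C@@H]2[C@H]([C@H]3O[C@@]3(C)C(=O)[C@@H]2OC(=O)[C@H](C)CC)[C@@H](C(C)C)C[C@@H]1OC(=O)/C=C(\C)CC | intermediate
20 | trans-hydrindane 2-acetylcyclopentanone (C7 unspecified), esters and methylene as in 19 | C=C1[C@@H]2[C@H](C(C(C)=O)C(=O)[C@@H]2OC(=O)[C@H](C)CC)[C@@H](C(C)C)C[C@@H]1OC(=O)/C=C(\C)CC | intermediate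
21 | CNP0224363.1 | C=C1[C@@H]2[C@H]([C@H]([C@H](C)O)C(=O)[C@@H]2OC(=O)[C@H](C)CC)[C@@H](C(C)C)C[C@@H]1OC(=O)/C=C(\C)CC | target

Total step count: 12
Longest linear sequence: 12 steps (1 and 2 to 21)

Steps most likely to fail

Step 11. The Lewis acid may ionise or transpose the allylic C6 ester, or traces of protic acid may move the exocyclic double bond into ring A, faster than the epoxide opens. Fallback: the ring contraction is run before C6 is oxygenated. Setting out from 16, BF3·OEt2 under the conditions of step 11 should give the acetylcyclopentanone without C6 oxygen F1. Zn(BH4)2 as in step 12 should give the hydroxyethyl ketone F2, and Et3SiCl/imidazole its triethylsilyl ether F3. SeO2/t-BuOOH as in step 9 should give the C6 α-alcohol F4, and DCC/DMAP with 18 the C6 enoate silyl ether F5. HF·pyridine in THF then removes the silyl group and the route is rejoined at 21.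

Step 12. Hydride may be delivered to the ring ketone, the first-formed zinc ketol chelate may be reduced a second time, or deprotonation at the acidic C7 may stall the reduction. Fallback: substrate control is replaced by enzyme control. From 20, the NADH-dependent (S)-selective alcohol dehydrogenase of Rhodococcus ruber (ADH-A) is used with i-PrOH as hydride donor in phosphate buffer (pH 7, 30 °C). It reduces methyl ketones and should leave a ketone flanked by two branched carbons untouched. Because C7 of 20 equilibrates through the enol, the isomer with the β branch should be drawn through to 21. No new compound arises (F0).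

Step 7. Oxygen transfer to the epoxy ketone enolate may show poor facial selectivity (attack syn to the epoxide oxygen). Fallback: C9 is hydroxylated before the epoxide is made. From 11, KN(SiMe3)2 and the same oxaziridine should give the α′-hydroxy enone F6, by axial attack on the cross-conjugated enolate with no epoxide to bias it. t-BuMe2SiOTf/2,6-lutidine gives the silyl ether F7, and H2O2/NaOH the silyloxy epoxy ketone F8. HF·pyridine then removes the silyl group and the route is rejoined at 14.

Further compounds
F1 | step 11 | ring-contracted 2-acetylcyclopentanone without C6 oxygen (C7 unspecified) | C=C1[C@@H]2[C@H](C(C(C)=O)C(=O)[C@@H]2OC(=O)[C@H](C)CC)[C@@H](C(C)C)CC1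
F2 | step 11 | hydroxyethyl ketone without C6 oxygen | C=C1[C@@H]2[C@H]([C@H]([C@H](C)O)C(=O)[C@@H]2OC(=O)[C@H](C)CC)[C@@H](C(C)C)CC1
F3 | step 11 | C10 triethylsilyl ether of F2 | C=C1[C@@H]2[C@H]([C@H]([C@H](C)O[Si](CC)(CC)CC)C(=O)[C@@H]2OC(=O)[C@H](C)CC)[C@@H](C(C)C)CC1
F4 | step 11 | C6 α-alcohol of F3 | C=C1[C@@H]2[C@H]([C@H]([C@H](C)O[Si](CC)(CC)CC)C(=O)[C@@H]2OC(=O)[C@H](C)CC)[C@@H](C(C)C)C[C@@H]1O
F5 | step 11 | C6 (E)-3-methylpent-2-enoate of F4 | C=C1[C@@H]2[C@H]([C@H]([C@H](C)O[Si](CC)(CC)CC)C(=O)[C@@H]2OC(=O)[C@H](C)CC)[C@@H](C(C)C)C[C@@H]1OC(=O)/C=C(\C)CC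
F0 | step 12 | none | none
F6 | step 7 | C9 β-hydroxy 2-methyl enone | C=C1[C@@H]2[C@H](C=C(C)C(=O)[C@@H]2O)[C@@H](C(C)C)CC1
F7 | step 7 | C9 tert-butyldimethylsilyl ether of F6 | C=C1[C@@H]2[C@H](C=C(C)C(=O)[C@@H]2O[Si](C)(C)C(C)(C)C)[C@@H](C(C)C)CC1
F8 | step 7 | C9 silyloxy α-epoxy ketone | C=C1[C@@H]2[C@H]([C@H]3O[C@@]3(C)C(=O)[C@@H]2O[Si](C)(C)C(C)(C)C)[C@@H](C(C)C)CC1
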